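**Retrosynthetic overview**
1. Feature used: each benzene ring (C1 = the CH2O carbon) has four adjacent heteroatom-bearing carbons, Br on C2 and C3 and OH on C4 and C5, and only C6 carries H. Read in pairs, the ring is three alkynes, C6≡C1, C2≡C3 and C4≡C5, with Si standing in for Br and B for OH.
2. The C–O–C bridge is cut into two copies of one aldehyde (reductive homo-etherification), so only one arene is built. The phenols stay TBS-masked until the last step because a free p-hydroxybenzyl ether ionises easily.
3. The arene is cut by [2+2+2] at C1–C2, C3–C4 and C5–C6 into diyne 6 (propargylic O tied to an alkynyl silicon) and the symmetrical diborylacetylene 7.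
4. Ring order: the oxasilole ring (C1, CH2, O, Si, C2) closes first, at the cobaltacycle stage, and the benzene ring second, both in step 3. The oxasilole opens again when C2–Si becomes C2–Br, which also frees the benzylic oxygen.
5. After ring construction B→OH comes before Si→Br. Br+ then meets the sluggish diisopropyl(alkoxy)silyl group on an oxygen-activated ring, and no C–B bond is exposed to bromine.

Key step: step 3

Assumption: 7 is bought as such, and all intermediates carry the ring numbering of the target (C1 bears CH2O).

**Step 1**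
Reactants: 1 trimethylsilylacetylene; 2 dichlorodiisopropylsilane
Product: 4 chlorodiisopropyl[(trimethylsilyl)ethynyl]silane, via lithium (trimethylsilyl)acetylide 3 (not isolated)
Conditions: 1, n-BuLi (1.0 equiv), THF, −78 °C; cannulated into 2 (1.5 equiv), THF, −78 °C → rt; distillation
Reagents that add atoms: none
Why: Nucleophilic substitution at silicon by a lithium acetylide, in which inverse addition to excess 2 and the two isopropyl groups should slow the second displacement enough to stop at the monochloride.

**Step 2**
Reactants: 4 chlorodiisopropyl[(trimethylsilyl)ethynyl]silane; 5 propargyl alcohol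
Product: 6 diisopropyl(prop-2-ynyloxy)[(trimethylsilyl)ethynyl]silane
Conditions: imidazole (2 equiv), CH2Cl2, 0 °C → rt
Reagents that add atoms: none
Why: Imidazole-promoted silyl ether formation from a primary alcohol and a chlorosilane, with the isopropyl groups making the Si–O bond of 6 robust to purification and both alkynyl–Si bonds inert to the weak base.

**Step 3**
Reactants: 6 diisopropyl(prop-2-ynyloxy)[(trimethylsilyl)ethynyl]silane; 7 bis(pinacolatoboryl)acetylene
Product: 9 1,1-diisopropyl-5,6-bis(pinacolatoboryl)-7-(trimethylsilyl)-1,3-dihydro-2,1-benzoxasilole, via CpCo cobaltacyclopentadiene 8 (not isolated)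
Conditions: 7 (2.5 equiv), CpCo(CO)2 (20 mol %), degassed xylenes, reflux, hν (visible lamp); 6 and the catalyst added by syringe pump over 10 h
Reagents that add atoms: none
Why: Heat and light strip CO from CpCo(CO)2, and the monovalent CpCo fragment binds both alkynes of 6 and couples them oxidatively to the trivalent cobaltacyclopentadiene 8, with C6–H and C3–SiMe3 next to the metal. This coupling makes C1–C2 and so closes the five-membered oxasilole ring (C1, CH2, O, Si, C2) intramolecularly, the three-atom CH2–O–Si tether leaving no other ring size open. Alkyne 7 then coordinates and inserts into a Co–C bond (or adds across the diene in a [4+2] sense), and reductive elimination makes C3–C4 and C5–C6, which closes the benzene ring and returns CpCo. The closest known reaction type is the CpCo(CO)2-catalysed [2+2+2] cocyclisation of alpha,omega-diynes with bis(trimethylsilyl)acetylene or with alkynyl pinacolboronates. No stereocentre is formed and no regiochemical choice exists, because the tether fixes C1 beside C2 and 7 is symmetrical; the selectivity needed is cross-cyclisation over self-reaction of the terminal alkyne of 6, secured by keeping 6 dilute against an excess of 7, which itself trimerises only slowly. The open point is the crowding along C2–Si, C3–Si, C4–B and C5–B, eased by flat Bpin groups that can turn out of the ring plane.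

**Step 4**
Reactants: 9 1,1-diisopropyl-5,6-bis(pinacolatoboryl)-7-(trimethylsilyl)-1,3-dihydro-2,1-benzoxasilole
Product: 10 1,1-diisopropyl-7-(trimethylsilyl)-1,3-dihydro-2,1-benzoxasilole-5,6-diol
Conditions: NaBO3·4H2O (6 equiv), THF/H2O 1:1, 0 °C → rt, Ar; aq NH4Cl/Na2S2O3 work-up; used crude
Reagents that add atoms: sodium perborate, [Na+].[Na+].O[B-]1(O)OO[B-](O)(O)OO1
Why: Organoborane oxidation, in which hydroperoxide adds to the Lewis-acidic boron atoms and each aryl carbon migrates from B to O at its own position, while both C–Si bonds should stay because Tamao–Fleming oxidation of a hindered diisopropyl(alkoxy)silane needs fluoride or strong base with heating and SiMe3 offers no heteroatom handle.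

**Step 5**
Reactants: 10 1,1-diisopropyl-7-(trimethylsilyl)-1,3-dihydro-2,1-benzoxasilole-5,6-diol
Product: 11 5,6-bis(tert-butyldimethylsilyloxy)-1,1-diisopropyl-7-(trimethylsilyl)-1,3-dihydro-2,1-benzoxasilole
Conditions: TBSOTf (2.5 equiv), 2,6-lutidine (4 equiv), CH2Cl2, 0 °C → rt
Reagents that add atoms: tert-butyldimethylsilyl triflate, CC(C)(C)[Si](C)(C)OS(=O)(=O)C(F)(F)F
Why: Silyl triflate silylation of phenols should reach even the C4 hydroxyl beside SiMe3, masks the air-sensitive catechol, keeps both oxygens as π-donors for the next step, and gives a group that fluoride removes at the end without acid.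

**Step 6**
Reactants: 11 5,6-bis(tert-butyldimethylsilyloxy)-1,1-diisopropyl-7-(trimethylsilyl)-1,3-dihydro-2,1-benzoxasilole
Product: 13 2,3-dibromo-4,5-bis(tert-butyldimethylsilyloxy)benzyl alcohol, via bromosilyl ether 12 (not isolated)
Conditions: Br2 (2.1 equiv), CH2Cl2, −78 → 0 °C, dark; then 48% aq HF, MeCN, 0 °C; NaHCO3/Na2S2O3 work-up
Reagents that add atoms: bromine, BrBr
Why: Double electrophilic ipso-bromodesilylation, in which Br+ attacks C2 (para to the C5 siloxy group) and C3 (ortho to the C4 siloxy group), where the beta-silicon effect, oxygen donation and relief of crowding all help, so both silicon groups should leave before the flanked C6–H reacts, and the alkyl O–Si bond of 12 is then cut by acidic fluoride, which is known to spare aryl TBS ethers.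

**Step 7**
Reactants: 13 2,3-dibromo-4,5-bis(tert-butyldimethylsilyloxy)benzyl alcohol
Product: 14 2,3-dibromo-4,5-bis(tert-butyldimethylsilyloxy)benzaldehyde
Conditions: Dess–Martin periodinane (1.2 equiv), CH2Cl2, 0 °C → rt
Reagents that add atoms: none
Why: Dess–Martin oxidation takes a primary benzylic alcohol to the aldehyde under near-neutral conditions that leave aryl silyl ethers and aryl bromides alone and cannot over-oxidise.

**Step 8**
Reactants: 14 2,3-dibromo-4,5-bis(tert-butyldimethylsilyloxy)benzaldehyde (two molecules)
Product: 16 bis[2,3-dibromo-4,5-bis(tert-butyldimethylsilyloxy)benzyl] ether, via triethylsilyl ether 15 (not isolated)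
Conditions: Et3SiH (1.2 equiv per aldehyde), TMSOTf (10 mol %), CH2Cl2, −20 → 0 °C
Reagents that add atoms: none
Why: Reductive etherification, in which acid-catalysed hydrosilylation of one aldehyde gives 15, 15 condenses with a second aldehyde to an oxocarbenium ion, and Et3SiH reduces this to the symmetrical dibenzyl ether, a known homocoupling of aromatic aldehydes in which the two bromines should damp re-ionisation of the product.

**Step 9**
Reactants: 16 bis[2,3-dibromo-4,5-bis(tert-butyldimethylsilyloxy)benzyl] ether
Product: 17 bis(2,3-dibromo-4,5-dihydroxybenzyl) ether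
Conditions: Bu4NF (4.4 equiv), AcOH (5 equiv), THF, 0 °C, Ar, short reaction time; pH 5 buffer work-up
Reagents that add atoms: none
Why: Fluoride desilylation cleaves aryl O–Si bonds within minutes, and the acetic acid buffer, low temperature and non-nucleophilic solvent keep the freed catechols protonated so that neither quinone methide formation at the p-hydroxybenzyl ether nor air oxidation should set in.

**Compound list**
1 | trimethylsilylacetylene | C#C[Si](C)(C)C | starting material
2 | dichlorodiisopropylsilane | CC(C)[Si](Cl)(Cl)C(C)C | starting material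
3 | lithium (trimethylsilyl)acetylide | [Li]C#C[Si](C)(C)C | intermediate
4 | chlorodiisopropyl[(trimethylsilyl)ethynyl]silane | CC(C)[Si](Cl)(C#C[Si](C)(C)C)C(C)C | intermediate
5 | propargyl alcohol | C#CCO | starting material
6 | diisopropyl(prop-2-ynyloxy)[(trimethylsilyl)ethynyl]silane | C#CCO[Si](C(C)C)(C(C)C)C#C[Si](C)(C)C | intermediate
7 | bis(pinacolatoboryl)acetylene | CC1(C)OB(C#CB2OC(C)(C)C(C)(C)O2)OC1(C)C | starting material
8 | cyclopentadienyl cobaltacyclopentadiene from 6 (Co bound to C6–H and C3–SiMe3, fused to the oxasilole ring) | C[Si](C)(C)C1=C2C(=C[Co+]1)CO[Si]2(C(C)C)C(C)C.c1cc[cH-]c1 | intermediate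
9 | 1,1-diisopropyl-5,6-bis(pinacolatoboryl)-7-(trimethylsilyl)-1,3-dihydro-2,1-benzoxasilole | C[Si](C)(C)c1c(B2OC(C)(C)C(C)(C)O2)c(B2OC(C)(C)C(C)(C)O2)cc2CO[Si](C(C)C)(C(C)C)c12 | intermediate
10 | 1,1-diisopropyl-7-(trimethylsilyl)-1,3-dihydro-2,1-benzoxasilole-5,6-diol | C[Si](C)(C)c1c(O)c(O)cc2CO[Si](C(C)C)(C(C)C)c12 | intermediate
11 | 5,6-bis(tert-butyldimethylsilyloxy)-1,1-diisopropyl-7-(trimethylsilyl)-1,3-dihydro-2,1-benzoxasilole | C[Si](C)(C)c1c(O[Si](C)(C)C(C)(C)C)c(O[Si](C)(C)C(C)(C)C)cc2CO[Si](C(C)C)(C(C)C)c12 | intermediate
12 | bromo{[2,3-dibromo-4,5-bis(tert-butyldimethylsilyloxy)phenyl]methoxy}diisopropylsilane | CC(C)[Si](Br)(OCc1cc(O[Si](C)(C)C(C)(C)C)c(O[Si](C)(C)C(C)(C)C)c(Br)c1Br)C(C)C | intermediate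
13 | 2,3-dibromo-4,5-bis(tert-butyldimethylsilyloxy)benzyl alcohol | OCc1cc(O[Si](C)(C)C(C)(C)C)c(O[Si](C)(C)C(C)(C)C)c(Br)c1Br | intermediate
14 | 2,3-dibromo-4,5-bis(tert-butyldimethylsilyloxy)benzaldehyde | O=Cc1cc(O[Si](C)(C)C(C)(C)C)c(O[Si](C)(C)C(C)(C)C)c(Br)c1Br | intermediate
15 | [2,3-dibromo-4,5-bis(tert-butyldimethylsilyloxy)benzyloxy]triethylsilane | CC[Si](CC)(CC)OCc1cc(O[Si](C)(C)C(C)(C)C)c(O[Si](C)(C)C(C)(C)C)c(Br)c1Br | intermediate
16 | bis[2,3-dibromo-4,5-bis(tert-butyldimethylsilyloxy)benzyl] ether | CC(C)(C)[Si](C)(C)Oc1cc(COCc2cc(O[Si](C)(C)C(C)(C)C)c(O[Si](C)(C)C(C)(C)C)c(Br)c2Br)c(Br)c(Br)c1O[Si](C)(C)C(C)(C)C | intermediate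
17 | bis(2,3-dibromo-4,5-dihydroxybenzyl) ether | Oc1cc(COCc2cc(O)c(O)c(Br)c2Br)c(Br)c(Br)c1O | target

Total step count: 9. Longest linear sequence: 9 steps (1 or 2 → 17).

**Steps most likely to fail**

Step 3. The terminal alkyne of 6 may oligomerise on cobalt faster than the crowded cobaltacycle takes up 7, or the cobaltacycle may collapse to a cyclobutadiene complex. The fallback sets out from 7 (with 6) and comes back at 9. It puts the reluctant alkyne on the metal first. 7 is stirred with Co2(CO)8 (1 equiv) in toluene at rt to give the alkyne-bridged zerovalent cobalt complex Co2(CO)6[μ-bis(pinacolatoboryl)acetylene] F1. F1 is then heated with 6 in xylenes. This stoichiometric cocyclisation of preformed alkynylboronate–Co2(CO)6 complexes with alpha,omega-diynes is known chemistry. Every metal unit already carries 7, so cross-selection no longer depends on which alkyne binds faster.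

Step 6. Cleavage of the hindered C2–Si bond may be slow, which would let bromination at C6–H or acid-induced loss of silicon compete. The fallback sets out from 11 and comes back at 13.
- 11 is treated with only 1 equiv of Br2 at −78 °C. This should exchange the better-leaving, more strained SiMe3 group and stop at 7-bromo-5,6-bis(tert-butyldimethylsilyloxy)-1,1-diisopropyl-1,3-dihydro-2,1-benzoxasilole F2.
- The smaller electrophile H+ then takes over. CF3CO2H in CH2Cl2 at 0 °C protodesilylates C2 (para to the C5 siloxy group) to {[3-bromo-4,5-bis(tert-butyldimethylsilyloxy)phenyl]methoxy}diisopropylsilyl trifluoroacetate F3.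
- Aqueous HF in MeCN frees 3-bromo-4,5-bis(tert-butyldimethylsilyloxy)benzyl alcohol F4.
- NBS in MeCN at 0 °C brominates para to the C5 oxygen, at C2, the intrinsically most nucleophilic and less shielded of the two open positions, to give 13.

Step 8. The benzylic position may be over-reduced, the product may ionise under the acid catalyst, or condensation may stall at the ortho-bromo aldehyde. The fallback sets out from 13 and comes back at 16, and step 7 falls away. Part of 13 is converted by an Appel reaction (CBr4, PPh3, CH2Cl2, 0 °C) into 2,3-dibromo-4,5-bis(tert-butyldimethylsilyloxy)benzyl bromide F5. F5 alkylates the remaining 13 under Ag2O (CH2Cl2, 4 Å molecular sieves, dark, rt). This base-free Williamson-type etherification spares aryl silyl ethers.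

**Further compounds**
F1 | step 3 | Co2(CO)6[μ-bis(pinacolatoboryl)acetylene] | CC1(C)OB(OC1(C)C)C23C4(B5OC(C)(C)C(C)(C)O5)[Co]2(=C=O)(=C=O)(=C=O)[Co]34(=C=O)(=C=O)=C=O
F2 | step 6 | 7-bromo-5,6-bis(tert-butyldimethylsilyloxy)-1,1-diisopropyl-1,3-dihydro-2,1-benzoxasilole | Brc1c(O[Si](C)(C)C(C)(C)C)c(O[Si](C)(C)C(C)(C)C)cc2CO[Si](C(C)C)(C(C)C)c12
F3 | step 6 | {[3-bromo-4,5-bis(tert-butyldimethylsilyloxy)phenyl]methoxy}diisopropylsilyl trifluoroacetate | CC(C)[Si](OC(=O)C(F)(F)F)(OCc1cc(Br)c(O[Si](C)(C)C(C)(C)C)c(O[Si](C)(C)C(C)(C)C)c1)C(C)C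
F4 | step 6 | 3-bromo-4,5-bis(tert-butyldimethylsilyloxy)benzyl alcohol | OCc1cc(Br)c(O[Si](C)(C)C(C)(C)C)c(O[Si](C)(C)C(C)(C)C)c1
F5 | step 8 | 2,3-dibromo-4,5-bis(tert-butyldimethylsilyloxy)benzyl bromide | BrCc1cc(O[Si](C)(C)C(C)(C)C)c(O[Si](C)(C)C(C)(C)C)c(Br)c1Br
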